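**Retrosynthetic overview**
- The pyranone is not joined to the arene through the CH2 bridge (the usual pyranone + CH2O + acylphloroglucinol coupling). It is built last by cutting pyranone C3–C4 and O1–C2, which gives an aryl-fused dihydrocoumarin plus methylketene dimer (itself made from two molecules of propanoyl chloride). This is a lactone-to-lactone ring switch that also frees the phenol.
- The dihydrocoumarin lactone (bridge CH2 and the future pyranone C2/C3) comes from the C2-symmetric acylphloroglucinol methyl ether and acrylic acid by hydroarylation/lactonisation.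
- The aryl ketone comes from directed ortho-metalation of bis-MOM 5-methoxyresorcinol and the Weinreb amide of (R)-2-methylbutanoic acid, so the stereocentre is bought and never passes through an enolisable acylium ion.
- Ring order: benzene ring bought, then the chromanone (lactone) ring, then the pyranone ring, formed last while the chromanone ring opens.

Assumption: (R)-2-methylbutanoic acid (CAS 32231-50-8, ≥98% ee) is taken as commercially available; the target is drawn as the 4-hydroxy-2-pyranone tautomer of the given SMILES.

Step 1
Reactants: 1 (R)-2-methylbutanoic acid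
Product: 3 (R)-N-methoxy-N,2-dimethylbutanamide, via acyl imidazolide 2 (not isolated)
Conditions: CDI (1.1 equiv), CH2Cl2, 0 → 23 °C, 1 h; then MeNH(OMe)·HCl (1.2 equiv), 23 °C, 12 h
Reagents that add atoms: N,O-dimethylhydroxylamine hydrochloride, CNOC.Cl
Why: CDI-mediated amidation (Weinreb amide synthesis) proceeds through the acyl imidazolide without any base strong enough to form a ketene or enolate, so the purchased (R)-stereocentre is carried over unchanged.

Step 2
Reactants: 4 5-methoxybenzene-1,3-diol
Product: 5 1-methoxy-3,5-bis(methoxymethoxy)benzene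
Conditions: NaH (2.4 equiv), DMF, 0 °C; MOMCl (2.4 equiv), 0 → 23 °C, 3 h
Reagents that add atoms: chloromethyl methyl ether (MOMCl), COCCl
Why: Williamson-type O-alkylation (MOM protection) of both phenols installs the strongest oxygen-based directing groups for the next step and leaves again under mild acid.

Step 3
Reactants: 5 1-methoxy-3,5-bis(methoxymethoxy)benzene (1.3 equiv); 3 (R)-N-methoxy-N,2-dimethylbutanamide (1.0 equiv)
Product: 8 (R)-1-[4-methoxy-2,6-bis(methoxymethoxy)phenyl]-2-methylbutan-1-one, via aryllithium 6 (not isolated), via tetrahedral lithium adduct 7 (not isolated)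
Conditions: n-BuLi (1.25 equiv), THF, 0 °C, 1 h; then 3, −78 → 0 °C, 2 h; cold 0.5 M HCl quench
Reagents that add atoms: none
Why: Directed ortho-metalation takes place at the CH flanked by two cooperating OMOM groups (stronger than the OMOM/OMe sites), and the Weinreb ketone synthesis stops at the chelated tetrahedral adduct, so the ketone is released only on quench and its α-stereocentre never meets base.

Step 4
Reactants: 8 (R)-1-[4-methoxy-2,6-bis(methoxymethoxy)phenyl]-2-methylbutan-1-one
Product: 9 (R)-1-(2,6-dihydroxy-4-methoxyphenyl)-2-methylbutan-1-one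
Conditions: HCl (0.5 M in MeOH), 40 °C, 3 h
Reagents that add atoms: none
Why: Acid-catalysed transacetalisation (MOM ether cleavage) in methanol removes the formaldehyde unit as dimethoxymethane, and these mild conditions do not enolise the hindered, hydrogen-bonded aryl ketone.

Step 5
Reactants: 9 (R)-1-(2,6-dihydroxy-4-methoxyphenyl)-2-methylbutan-1-one; 10 acrylic acid (1.5 equiv)
Product: 12 7-hydroxy-5-methoxy-8-[(2R)-2-methylbutanoyl]-3,4-dihydro-2H-chromen-2-one, via arylpropanoic acid 11 (not isolated)
Conditions: Amberlyst-15 (dry), toluene, 90 °C, 12 h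
Reagents that add atoms: none
Why: Brønsted-acid hydroarylation (Friedel–Crafts conjugate addition) of acrylic acid occurs at C3 of 9 (C3 and C5 are equivalent by symmetry, ortho/para to three oxygen donors and meta to the acyl group) and is followed by lactonisation onto the only neighbouring OH, the standard phenol + acrylic acid dihydrocoumarin synthesis, with the stereocentre untouched.

Step 6
Reactants: 13 propanoyl chloride (2 molecules per molecule of product)
Product: 15 (Z)-4-ethylidene-3-methyloxetan-2-one (methylketene dimer; racemic), via methylketene 14 (not isolated)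
Conditions: i-Pr2NEt (1.0 equiv per acid chloride), quinuclidine (5 mol%), CH2Cl2, 23 °C, 6 h; pentane, filter, bulb-to-bulb distil under reduced pressure, use at once
Reagents that add atoms: propanoyl chloride (the second molecule of 13, which supplies the other C3 half of the dimer), CCC(=O)Cl
Why: Dehydrochlorination turns each of the two molecules of propanoyl chloride into methylketene, and nucleophilic-amine-catalysed head-to-tail [2+2] ketene dimerisation (ammonium enolate of one ketene acylated by the second, then β-lactone closure) gives the dimer, whose ring stereocentre and alkene geometry are irrelevant because both are erased in step 7.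

Step 7
Reactants: 12 7-hydroxy-5-methoxy-8-[(2R)-2-methylbutanoyl]-3,4-dihydro-2H-chromen-2-one; 15 (Z)-4-ethylidene-3-methyloxetan-2-one (1.3 equiv)
Product: 18 3-({2,4-dihydroxy-6-methoxy-3-[(2R)-2-methylbutanoyl]phenyl}methyl)-6-ethyl-4-hydroxy-5-methyl-2H-pyran-2-one, via dilithium enolate 16 (not isolated), via acylated lactone 17 (not isolated)
Conditions: LiHMDS (2.2 equiv), THF, −78 °C, 30 min; then 15, −78 → 23 °C, 3 h; 1 M HCl work-up
Reagents that add atoms: none
Why: Proposed new method: LiHMDS, too weak and hindered to remove the tertiary α-H of the phenoxide-conjugated, Li-chelated aryl ketone, forms the phenoxide/lactone-enolate 16, whose C3 attacks the strained β-lactone carbonyl of 15 (Claisen-type C-acylation with acyl–oxygen ring opening) to give the 1,3,5-tricarbonyl enolate 17, and the enolate oxygen released by that ring opening then closes onto the activated aryl-lactone carbonyl and expels the phenoxide (translactonisation) to give the 4-hydroxy-2-pyranone, so no new stereocentre is formed and the labile centres of 15 and 17 are erased; the closest known reaction types are the diketene/malonate-carbanion synthesis of 4-hydroxy-2-pyranones, the base-induced conversion of alkylketene dimers into 2-pyranone trimers and the cyclisation of 3,5-dioxo esters to 4-hydroxy-2-pyranones.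

**Compound list**
1 | (R)-2-methylbutanoic acid | OC(=O)[C@H](C)CC | starting material
2 | (R)-1-(1H-imidazol-1-yl)-2-methylbutan-1-one (acyl imidazolide) | O=C([C@H](C)CC)n1ccnc1 | intermediate
3 | (R)-N-methoxy-N,2-dimethylbutanamide | CON(C)C(=O)[C@H](C)CC | intermediate
4 | 5-methoxybenzene-1,3-diol (5-methoxyresorcinol) | COc1cc(O)cc(O)c1 | starting material
5 | 1-methoxy-3,5-bis(methoxymethoxy)benzene | COCOc1cc(OC)cc(OCOC)c1 | intermediate
6 | [4-methoxy-2,6-bis(methoxymethoxy)phenyl]lithium | [Li]c1c(OCOC)cc(OC)cc1OCOC | intermediate
7 | lithium (2R)-1-[methoxy(methyl)amino]-1-[4-methoxy-2,6-bis(methoxymethoxy)phenyl]-2-methylbutan-1-olate (tetrahedral adduct, C1 epimers) | [Li]OC(N(C)OC)([C@H](C)CC)c1c(OCOC)cc(OC)cc1OCOC | intermediate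
8 | (R)-1-[4-methoxy-2,6-bis(methoxymethoxy)phenyl]-2-methylbutan-1-one | O=C([C@H](C)CC)c1c(OCOC)cc(OC)cc1OCOC | intermediate
9 | (R)-1-(2,6-dihydroxy-4-methoxyphenyl)-2-methylbutan-1-one | O=C([C@H](C)CC)c1c(O)cc(OC)cc1O | intermediate
10 | acrylic acid | C=CC(=O)O | starting material
11 | 3-{2,4-dihydroxy-6-methoxy-3-[(2R)-2-methylbutanoyl]phenyl}propanoic acid | OC(=O)CCc1c(OC)cc(O)c(C(=O)[C@H](C)CC)c1O | intermediate
12 | 7-hydroxy-5-methoxy-8-[(2R)-2-methylbutanoyl]-3,4-dihydro-2H-chromen-2-one | O=C1CCc2c(OC)cc(O)c(C(=O)[C@H](C)CC)c2O1 | intermediate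
13 | propanoyl chloride | CCC(=O)Cl | starting material
14 | methylketene (prop-1-en-1-one) | CC=C=O | intermediate
15 | (Z)-4-ethylidene-3-methyloxetan-2-one (methylketene dimer, racemic at C3) | C/C=C1\OC(=O)C1C | intermediate
16 | dilithium phenoxide/lactone enolate of 12 | [Li]OC1=CCc2c(OC)cc(O[Li])c(C(=O)[C@H](C)CC)c2O1 | intermediate
17 | 7-hydroxy-5-methoxy-8-[(2R)-2-methylbutanoyl]-3-(2-methyl-3-oxopentanoyl)-3,4-dihydro-2H-chromen-2-one (present as its lithium enolate; labile centres unassigned) | CCC(=O)C(C)C(=O)C1Cc2c(OC)cc(O)c(C(=O)[C@H](C)CC)c2OC1=O | intermediate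
18 | 3-({2,4-dihydroxy-6-methoxy-3-[(2R)-2-methylbutanoyl]phenyl}methyl)-6-ethyl-4-hydroxy-5-methyl-2H-pyran-2-one | CCc1oc(=O)c(Cc2c(OC)cc(O)c(C(=O)[C@H](C)CC)c2O)c(O)c1C | target

**Totals**
Total step count: 7. Longest linear sequence: 5 steps (1 → 3 → 8 → 9 → 12 → 18, or equally 4 → 5 → 8 → 9 → 12 → 18).

**Three steps most likely to fail**

1. Step 7 (ring-switch annulation). The cascade is unprecedented as a whole. The enolate 16 may deprotonate 15 instead of adding to it, the aryl-lactone enolate may fragment to a tethered ketene/phenoxide, the phenoxide may be O-acylated, and the ee of the product must be checked by chiral HPLC. The fallback sets out from 9 and comes back at 18 by the conventional methylene-bridge coupling. (Z)-3-(Trimethylsilyloxy)pent-2-ene and malonyl dichloride (Et2O, −78 °C → 23 °C) give 6-ethyl-4-hydroxy-5-methyl-2H-pyran-2-one F1. Eschenmoser's salt (CH2Cl2, 23 °C) converts it into the Mannich base 3-[(dimethylamino)methyl]-6-ethyl-4-hydroxy-5-methyl-2H-pyran-2-one F2. Warming F2 with an excess of 9 (MeCN, 60 °C) eliminates dimethylamine to a 3-methylene-pyrandione, which is trapped at C3 of 9 to give 18.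

2. Step 5 (hydroarylation). The acyl group slows the arene, and hot acid could cause bis-alkylation or erode the ee. The fallback sets out from 9 and comes back at 12 under near-neutral conditions. A three-component Yonemitsu-type condensation of 9 with aqueous formaldehyde and Meldrum's acid (cat. L-proline, MeCN, 23 °C) gives 5-({2,4-dihydroxy-6-methoxy-3-[(2R)-2-methylbutanoyl]phenyl}methyl)-2,2-dimethyl-1,3-dioxane-4,6-dione F3. Warming in pyridine (90 °C) lactonises it, with loss of acetone, to 7-hydroxy-5-methoxy-8-[(2R)-2-methylbutanoyl]-2-oxochromane-3-carboxylic acid F4, which decarboxylates in the same pot to 12.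

3. Step 3 (metalation/acylation). Lithiation at a site between OMOM and OMe would give the wrong isomer, and the hindered aryllithium may add slowly to the α-branched amide. The fallback sets out from 3 and comes back at 9 by using symmetry instead of directing-group competition. 1,3,5-Trimethoxybenzene, which has only one kind of ring hydrogen, is lithiated (n-BuLi, THF, 0 °C) and added to 3 to give (R)-2-methyl-1-(2,4,6-trimethoxyphenyl)butan-1-one F5. Excess BCl3 (CH2Cl2, 0 → 23 °C) then cleaves only the two carbonyl-chelated ortho methyl ethers to give 9.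

**Further compounds**
F1 | step 7 | 6-ethyl-4-hydroxy-5-methyl-2H-pyran-2-one | CCc1oc(=O)cc(O)c1C
F2 | step 7 | 3-[(dimethylamino)methyl]-6-ethyl-4-hydroxy-5-methyl-2H-pyran-2-one | CCc1oc(=O)c(CN(C)C)c(O)c1C
F3 | step 5 | 5-({2,4-dihydroxy-6-methoxy-3-[(2R)-2-methylbutanoyl]phenyl}methyl)-2,2-dimethyl-1,3-dioxane-4,6-dione | CC1(C)OC(=O)C(Cc2c(OC)cc(O)c(C(=O)[C@H](C)CC)c2O)C(=O)O1
F4 | step 5 | 7-hydroxy-5-methoxy-8-[(2R)-2-methylbutanoyl]-2-oxochromane-3-carboxylic acid | OC(=O)C1Cc2c(OC)cc(O)c(C(=O)[C@H](C)CC)c2OC1=O
F5 | step 3 | (R)-2-methyl-1-(2,4,6-trimethoxyphenyl)butan-1-one | O=C([C@H](C)CC)c1c(OC)cc(OC)cc1OC
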